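Everything rests on cutting ring A (C1'–C6') across C5'–C6' and C3'–C4'. The carbinol carbon C1' and the bromomethine C4' stand 1,4 to each other, with the gem-dimethyl carbon C3' next to C4'. This is the pattern of a 'para' [4+2] adduct of a 2-silyloxydiene. In one operation a chiral oxazaborolidinium catalyst joins the silyl dienol ether of mesityl oxide and methyl acrylate, closes ring A and sets C4'. That centre steers vinyl addition at C1', is then erased, and is rebuilt from C1' by hydrogen atom transfer to a vinyl bromide. A sister cycloaddition gives the hydrindane, and a hydrosilylation–aldol step joins both halves.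

Key step: step 2

Locants: hydrindane C1–C7a. C1 bears the side chain, C2 the OH, C3a the angular methyl, C4 the Br, C7 the Me and OH, and C7a the ring-fusion H. C8 is the acetoxy carbinol carbon. Ring A is C1'–C6', with C1' the carbinol, C3' CMe2 and C4' CHBr.

Assumption: the sense of induction of the oxazaborolidinium catalyst is taken from its behaviour with simple dienes and acrylates. If the hindered dienes inverted it, the mirror-image catalyst would be used in steps 2 and 8.

**Step 1**
Reactants: 1 mesityl oxide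
Product: 2 2-(tert-butyldimethylsilyloxy)-4-methylpenta-1,3-diene
Conditions: LiN(i-Pr)2, THF, −78 °C; t-BuMe2SiOTf, −78 → 0 °C
Reagents that add atoms: tert-butyldimethylsilyl triflate CC(C)(C)[Si](C)(C)OS(=O)(=O)C(F)(F)F
Why: Kinetic deprotonation at the acetyl methyl group and O-silylation (silyl enol ether formation) should give the cross-conjugated 2-silyloxydiene without touching the isopropylidene methyls, and no stereocentre is formed.

**Step 2**
Reactants: 2 2-(tert-butyldimethylsilyloxy)-4-methylpenta-1,3-diene; 3 methyl acrylate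
Product: 5 methyl (S)-2,2-dimethyl-4-oxocyclohexane-1-carboxylate, via silyl enol ether cycloadduct 4 (not isolated)
Conditions: (R)-3,3-diphenyl-1-(o-tolyl)tetrahydropyrrolo[1,2-c][1,3,2]oxazaborole·HNTf2 (10 mol %), CH2Cl2, −78 → −20 °C; then 1 M HCl, THF, 0 °C
Reagents that add atoms: none
Why: The boron-bound acrylate reacts with the electron-rich diene in a normal-demand, strongly asynchronous [4π+2π] cycloaddition in which the C5'–C6' bond (diene CH2 to acrylate CH2) runs ahead of the C3'–C4' bond; in the stepwise limit this is a Mukaiyama–Michael addition followed by 6-endo-trig closure of the boron enolate on the silyloxocarbenium-activated isopropylidene carbon. The closest known reaction type is the oxazaborolidinium-catalysed enantioselective Diels–Alder reaction of acrylates with 2-silyloxy-1,3-dienes, and strong Lewis acids are known to force 4,4-disubstituted 2-silyloxydienes into such cycloadditions. Ring A closes as a six-membered ring, suprafacially on both partners. The only new stereocentre, C4', is set by the catalyst, whose aryl groups shield one face of the bound acrylate, so the diene terminus adds to the open face and gives the S ester. The step needs 'para' regioselectivity and [4+2] rather than [2+2] or open-chain Michael chemistry; the 2-silyloxy group puts the largest HOMO coefficient on the CH2 terminus, and the 2-substituent biases the diene towards the s-cis form, which keeps the reacting ends close.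

**Step 3**
Reactants: 5 methyl (S)-2,2-dimethyl-4-oxocyclohexane-1-carboxylate
Product: 7 methyl (1S,4R)-2,2-dimethyl-4-(triethylsilyloxy)-4-vinylcyclohexane-1-carboxylate, via bromomagnesium alkoxide 6 (not isolated)
Conditions: CH2=CHMgBr, CeCl3, THF, −78 °C; then Et3SiOTf, −78 → 0 °C
Reagents that add atoms: vinylmagnesium bromide C=C[Mg]Br; triethylsilyl triflate CC[Si](CC)(CC)OS(=O)(=O)C(F)(F)F
Why: Chemoselective Grignard 1,2-addition to the ketone (the ester next to CMe2 is far slower) takes place on the chair with equatorial ester, where the axial C3' methyl blocks axial attack, so vinyl enters equatorially, trans to the ester, and sets C1' with axial oxygen, which is silylated in the same flask.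

**Step 4**
Reactants: 7 methyl (1S,4R)-2,2-dimethyl-4-(triethylsilyloxy)-4-vinylcyclohexane-1-carboxylate
Product: 9 (R)-2,2-dimethyl-4-(triethylsilyloxy)-4-vinylcyclohexan-1-one, via ketene silyl acetal 8 (not isolated)
Conditions: LiN(i-Pr)2, Me3SiCl, THF, −78 → 0 °C; evaporate; O3 (1 equiv), CH2Cl2, −78 °C; Me2S
Reagents that add atoms: ozone [O-][O+]=O; chlorotrimethylsilane C[Si](C)(C)Cl (its atoms stay only in 8)
Why: Ester enolate O-silylation followed by ozonolysis of the ketene silyl acetal, by far the most electron-rich alkene present, excises the carboxyl carbon as a carbonate and leaves the C4' ketone, erasing the relay stereocentre once C1' is in place.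

**Step 5**
Reactants: 9 (R)-2,2-dimethyl-4-(triethylsilyloxy)-4-vinylcyclohexan-1-one
Product: 11 (R)-[(4-bromo-5,5-dimethyl-1-vinylcyclohex-3-en-1-yl)oxy]triethylsilane, via hydrazone 10 (not isolated)
Conditions: N2H4·H2O, Et3N, EtOH, 80 °C, argon; evaporate; NBS, pyridine, CH2Cl2, −10 °C; then DBU, rt
Reagents that add atoms: N-bromosuccinimide O=C1CCC(=O)N1Br; hydrazine NN (its atoms stay only in 10)
Why: In this Barton-type vinyl halide synthesis, oxidation of the hydrazone by electrophilic bromine passes through the diazo compound and an α-bromo cation that can lose a proton only from C5', which fixes the C4'=C5' vinyl bromide under basic conditions that spare the silyl ether and the vinyl group.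

**Step 6**
Reactants: 11 (R)-[(4-bromo-5,5-dimethyl-1-vinylcyclohex-3-en-1-yl)oxy]triethylsilane
Product: 12 (R)-4-bromo-5,5-dimethyl-1-(triethylsilyloxy)cyclohex-3-ene-1-carbaldehyde
Conditions: OsO4 (2 mol %), NaIO4, 2,6-lutidine, dioxane/H2O, rt
Reagents that add atoms: sodium periodate [Na+].[O-]I(=O)(=O)=O
Why: Lemieux–Johnson cleavage attacks the monosubstituted vinyl group much faster than the electron-poor trisubstituted vinyl bromide next to CMe2 and gives the non-enolisable α-silyloxy aldehyde with C1' untouched.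

**Step 7**
Reactants: 13 1-acetyl-2-methylcyclopentene
Product: 14 tert-butyl(dimethyl){[1-(2-methylcyclopent-1-en-1-yl)vinyl]oxy}silane
Conditions: LiN(i-Pr)2, THF, −78 °C; t-BuMe2SiOTf, −78 → 0 °C
Reagents that add atoms: tert-butyldimethylsilyl triflate CC(C)(C)[Si](C)(C)OS(=O)(=O)C(F)(F)F
Why: Kinetic deprotonation of the acetyl methyl group and O-silylation (silyl enol ether formation) should give the 2-silyloxydiene whose far terminus is the methyl-bearing ring carbon, the future C3a.

**Step 8**
Reactants: 14 tert-butyl(dimethyl){[1-(2-methylcyclopent-1-en-1-yl)vinyl]oxy}silane; 3 methyl acrylate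
Product: 15 methyl (3aR,4R)-7-(tert-butyldimethylsilyloxy)-3a-methyl-2,3,3a,4,5,6-hexahydro-1H-indene-4-carboxylate
Conditions: (S)-3,3-diphenyl-1-(o-tolyl)tetrahydropyrrolo[1,2-c][1,3,2]oxazaborole·HNTf2 (20 mol %), CH2Cl2, −78 → −20 °C; Et3N quench
Reagents that add atoms: none
Why: This is the same catalytic enantioselective Diels–Alder reaction type as step 2, now with the mirror-image catalyst: C4 is set by catalyst control, the quaternary C3a by endo addition (ring CH2 C3 cis to the ester), 'para' regiochemistry follows from the silyloxy group, and any exo adduct is a separable diastereomer.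

**Step 9**
Reactants: 15 methyl (3aR,4R)-7-(tert-butyldimethylsilyloxy)-3a-methyl-2,3,3a,4,5,6-hexahydro-1H-indene-4-carboxylate
Product: 16 methyl (3aR,4R)-3a-methyl-7-oxo-3,3a,4,5,6,7-hexahydro-2H-indene-4-carboxylate
Conditions: Pd(OAc)2 (1.1 equiv), MeCN, 40 °C
Reagents that add atoms: none
Why: In this Saegusa–Ito oxidation, palladation at C7a and β-hydride elimination, possible only towards C1 because C3a is quaternary, should give the C1=C7a enone regiospecifically.

**Step 10**
Reactants: 16 methyl (3aR,4R)-3a-methyl-7-oxo-3,3a,4,5,6,7-hexahydro-2H-indene-4-carboxylate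
Product: 18 methyl (3aR,4R,7R)-3a,7-dimethyl-7-(triethylsilyloxy)-3,3a,4,5,6,7-hexahydro-2H-indene-4-carboxylate, via bromomagnesium alkoxide 17 (not isolated)
Conditions: MeMgBr, CeCl3, THF, −78 °C; then Et3SiOTf, −78 → 0 °C
Reagents that add atoms: methylmagnesium bromide C[Mg]Br; triethylsilyl triflate CC[Si](CC)(CC)OS(=O)(=O)C(F)(F)F
Why: In this cerium-assisted Grignard 1,2-addition the axial C3a methyl shields the axial trajectory, so methyl enters equatorially from the opposite face and sets C7 with the oxygen axial and cis to the angular methyl, while the hindered ester survives and the alkoxide is silylated in situ.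

**Step 11**
Reactants: 18 methyl (3aR,4R,7R)-3a,7-dimethyl-7-(triethylsilyloxy)-3,3a,4,5,6,7-hexahydro-2H-indene-4-carboxylate
Product: 20 (3aS,7R)-3a,7-dimethyl-7-(triethylsilyloxy)-2,3,3a,5,6,7-hexahydro-4H-inden-4-one, via ketene silyl acetal 19 (not isolated)
Conditions: LiN(i-Pr)2, Me3SiCl, THF, −78 → 0 °C; evaporate; O3 (1 equiv), CH2Cl2, −78 °C; Me2S
Reagents that add atoms: ozone [O-][O+]=O; chlorotrimethylsilane C[Si](C)(C)Cl (its atoms stay only in 19)
Why: Ketene silyl acetal formation and ozonolysis as in step 4 turn C4 into a ketone, and the hindered C1=C7a alkene between two quaternary carbons should react far more slowly with one equivalent of ozone.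

**Step 12**
Reactants: 20 (3aS,7R)-3a,7-dimethyl-7-(triethylsilyloxy)-2,3,3a,5,6,7-hexahydro-4H-inden-4-one
Product: 22 {[(3aS,7R)-4-bromo-3a,7-dimethyl-3,3a,6,7-tetrahydro-2H-inden-7-yl]oxy}triethylsilane, via hydrazone 21 (not isolated)
Conditions: N2H4·H2O, Et3N, EtOH, 80 °C, argon; evaporate; NBS, pyridine, CH2Cl2, −10 °C; then DBU, rt
Reagents that add atoms: N-bromosuccinimide O=C1CCC(=O)N1Br; hydrazine NN (its atoms stay only in 21)
Why: This Barton-type vinyl halide synthesis works as in step 5, and because C3a is quaternary the proton can be lost only from C5, giving the C4=C5 vinyl bromide.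

**Step 13**
Reactants: 22 {[(3aS,7R)-4-bromo-3a,7-dimethyl-3,3a,6,7-tetrahydro-2H-inden-7-yl]oxy}triethylsilane
Product: 23 (3aS,7R)-4-bromo-3a,7-dimethyl-7-(triethylsilyloxy)-3,3a,6,7-tetrahydro-2H-inden-2-one
Conditions: Rh2(cap)4 (dirhodium tetrakis(caprolactamate), 1 mol %), t-BuOOH, K2CO3, CH2Cl2, rt
Reagents that add atoms: tert-butyl hydroperoxide CC(C)(C)OO
Why: In this allylic C–H oxidation by tert-butylperoxy radicals, C2 is the only allylic CH2 of the electron-rich C1=C7a alkene (C7 and C3a carry no hydrogen), whereas C6, next to the electron-poor vinyl bromide and the quaternary C7, should react more slowly.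

**Step 14**
Reactants: 23 (3aS,7R)-4-bromo-3a,7-dimethyl-7-(triethylsilyloxy)-3,3a,6,7-tetrahydro-2H-inden-2-one; 12 (R)-4-bromo-5,5-dimethyl-1-(triethylsilyloxy)cyclohex-3-ene-1-carbaldehyde
Product: 25 trans-fused β-hydroxy ketone (1R,8R), via triethylsilyl enol ether 24 (not isolated)
Conditions: Pt2[(CH2=CHSiMe2)2O]3 (1 mol %), Et3SiH, toluene, 60 °C; evaporate; 12, BF3·OEt2, CH2Cl2, −78 °C; aq NaHCO3
Reagents that add atoms: triethylsilane CC[SiH](CC)CC (silicon stays only in 24)
Why: Platinum-catalysed 1,4-hydrosilylation delivers hydride to C7a from the face opposite to the axial C3a methyl and C7 silyloxy groups (trans fusion) and gives the C1=C2 silyl enol ether regiospecifically, and its Mukaiyama aldol addition occurs on the same open face of C1 through an open antiperiplanar transition state that keeps the bulky C1' residue anti to C7a, which sets C1 and the 8R carbinol (1,8-syn).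

**Step 15**
Reactants: 25 trans-fused β-hydroxy ketone (1R,8R)
Product: 26 β-acetoxy ketone
Conditions: Ac2O, DMAP, Et3N, CH2Cl2, 0 °C
Reagents that add atoms: acetic anhydride CC(=O)OC(C)=O
Why: DMAP-catalysed acylation meets a single free hydroxyl group (C8–OH) and is run cold and short to avoid β-elimination or retro-aldol cleavage.

**Step 16**
Reactants: 26 β-acetoxy ketone
Product: 27 (2R)-alcohol with both vinyl bromides intact
Conditions: (S)-2-methyl-CBS-oxazaborolidine (20 mol %), BH3·SMe2, THF, −20 °C; MeOH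
Reagents that add atoms: none
Why: In this CBS reduction the branched C1 acts as the large and C3H2 as the small flank, so the S catalyst delivers hydride to the face anti to the C1 side chain (matched with substrate bias) and gives the 2R alcohol cis to the side chain, while acetate, silyl ethers and vinyl bromides are inert.

**Step 17**
Reactants: 27 (2R)-alcohol with both vinyl bromides intact
Product: 28 7,1'-bis(triethylsilyl) ether of the target
Conditions: Co(acac)2 (25 mol %), t-BuOOH, Et3SiH, 1,4-cyclohexadiene, n-PrOH, rt, argon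
Reagents that add atoms: none
Why: In this cobalt-hydride hydrogen atom transfer hydrogenation of alkenyl halides, H adds to C5 and C5', and each α-bromo radical abstracts hydrogen from 1,4-cyclohexadiene along the axial trajectory anti to the axial methyl on the neighbouring quaternary carbon (C3a, C3'), so both bromines end equatorial (4S, 4'S), ring A being anchored by its equatorial C8 substituent.

**Step 18**
Reactants: 28 7,1'-bis(triethylsilyl) ether of the target
Product: 29 target CNP0166243.1
Conditions: HF·pyridine, THF, 0 °C → rt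
Reagents that add atoms: none
Why: Fluoride-mediated desilylation cleaves both tertiary triethylsilyl ethers under mildly acidic conditions that should avoid acetate migration, hydrolysis and loss of the secondary bromides.

**Compound list**

1 | mesityl oxide (4-methylpent-3-en-2-one) | CC(=O)C=C(C)C | starting material
2 | tert-butyl(dimethyl)[(4-methylpenta-1,3-dien-2-yl)oxy]silane | C=C(O[Si](C)(C)C(C)(C)C)C=C(C)C | intermediate
3 | methyl acrylate | C=CC(=O)OC | starting material
4 | methyl (S)-4-(tert-butyldimethylsilyloxy)-2,2-dimethylcyclohex-3-ene-1-carboxylate | CC(C)(C)[Si](C)(C)OC1=CC(C)(C)[C@@H](C(=O)OC)CC1 | intermediate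
5 | methyl (S)-2,2-dimethyl-4-oxocyclohexane-1-carboxylate | O=C1CC[C@H](C(=O)OC)C(C)(C)C1 | intermediate
6 | bromomagnesium alkoxide of methyl (1S,4R)-4-hydroxy-2,2-dimethyl-4-vinylcyclohexane-1-carboxylate | C=C[C@@]1(O[Mg]Br)CC[C@H](C(=O)OC)C(C)(C)C1 | intermediate
7 | methyl (1S,4R)-2,2-dimethyl-4-(triethylsilyloxy)-4-vinylcyclohexane-1-carboxylate | C=C[C@@]1(O[Si](CC)(CC)CC)CC[C@H](C(=O)OC)C(C)(C)C1 | intermediate
8 | ketene methyl trimethylsilyl acetal of 7 | C=C[C@@]1(O[Si](CC)(CC)CC)CCC(=C(OC)O[Si](C)(C)C)C(C)(C)C1 | intermediate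
9 | (R)-2,2-dimethyl-4-(triethylsilyloxy)-4-vinylcyclohexan-1-one | C=C[C@@]1(O[Si](CC)(CC)CC)CCC(=O)C(C)(C)C1 | intermediate
10 | hydrazone of 9 | C=C[C@@]1(O[Si](CC)(CC)CC)CCC(=NN)C(C)(C)C1 | intermediate
11 | (R)-[(4-bromo-5,5-dimethyl-1-vinylcyclohex-3-en-1-yl)oxy]triethylsilane | C=C[C@@]1(O[Si](CC)(CC)CC)CC=C(Br)C(C)(C)C1 | intermediate
12 | (R)-4-bromo-5,5-dimethyl-1-(triethylsilyloxy)cyclohex-3-ene-1-carbaldehyde | O=C[C@@]1(O[Si](CC)(CC)CC)CC=C(Br)C(C)(C)C1 | intermediate
13 | 1-acetyl-2-methylcyclopentene | CC(=O)C1=C(C)CCC1 | starting material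
14 | tert-butyl(dimethyl){[1-(2-methylcyclopent-1-en-1-yl)vinyl]oxy}silane | C=C(O[Si](C)(C)C(C)(C)C)C1=C(C)CCC1 | intermediate
15 | methyl (3aR,4R)-7-(tert-butyldimethylsilyloxy)-3a-methyl-2,3,3a,4,5,6-hexahydro-1H-indene-4-carboxylate | COC(=O)[C@@H]1CCC(O[Si](C)(C)C(C)(C)C)=C2CCC[C@]12C | intermediate
16 | methyl (3aR,4R)-3a-methyl-7-oxo-3,3a,4,5,6,7-hexahydro-2H-indene-4-carboxylate | COC(=O)[C@@H]1CCC(=O)C2=CCC[C@]12C | intermediate
17 | bromomagnesium alkoxide of methyl (3aR,4R,7R)-7-hydroxy-3a,7-dimethyl-3,3a,4,5,6,7-hexahydro-2H-indene-4-carboxylate | COC(=O)[C@@H]1CC[C@@](C)(O[Mg]Br)C2=CCC[C@]12C | intermediate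
18 | methyl (3aR,4R,7R)-3a,7-dimethyl-7-(triethylsilyloxy)-3,3a,4,5,6,7-hexahydro-2H-indene-4-carboxylate | COC(=O)[C@@H]1CC[C@@](C)(O[Si](CC)(CC)CC)C2=CCC[C@]12C | intermediate
19 | ketene methyl trimethylsilyl acetal of 18 | COC(O[Si](C)(C)C)=C1CC[C@@](C)(O[Si](CC)(CC)CC)C2=CCC[C@]12C | intermediate
20 | (3aS,7R)-3a,7-dimethyl-7-(triethylsilyloxy)-2,3,3a,5,6,7-hexahydro-4H-inden-4-one | O=C1CC[C@@](C)(O[Si](CC)(CC)CC)C2=CCC[C@]12C | intermediate
21 | hydrazone of 20 | NN=C1CC[C@@](C)(O[Si](CC)(CC)CC)C2=CCC[C@]12C | intermediate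
22 | {[(3aS,7R)-4-bromo-3a,7-dimethyl-3,3a,6,7-tetrahydro-2H-inden-7-yl]oxy}triethylsilane | BrC1=CC[C@@](C)(O[Si](CC)(CC)CC)C2=CCC[C@]12C | intermediate
23 | (3aS,7R)-4-bromo-3a,7-dimethyl-7-(triethylsilyloxy)-3,3a,6,7-tetrahydro-2H-inden-2-one | BrC1=CC[C@@](C)(O[Si](CC)(CC)CC)C2=CC(=O)C[C@]12C | intermediate
24 | (3aS,7R,7aS)-4-bromo-3a,7-dimethyl-2,7-bis(triethylsilyloxy)-3a,6,7,7a-tetrahydro-3H-indene | BrC1=CC[C@@](C)(O[Si](CC)(CC)CC)[C@H]2C=C(O[Si](CC)(CC)CC)C[C@]12C | intermediate
25 | (1R,3aS,7R,7aS)-4-bromo-1-{(R)-[(R)-4-bromo-5,5-dimethyl-1-(triethylsilyloxy)cyclohex-3-en-1-yl](hydroxy)methyl}-3a,7-dimethyl-7-(triethylsilyloxy)-1,3,3a,6,7,7a-hexahydro-2H-inden-2-one | O[C@H]([C@@H]1C(=O)C[C@]2(C)C(Br)=CC[C@@](C)(O[Si](CC)(CC)CC)[C@@H]12)[C@@]1(O[Si](CC)(CC)CC)CC=C(Br)C(C)(C)C1 | intermediate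
26 | C8 acetate of 25 | CC(=O)O[C@H]([C@@H]1C(=O)C[C@]2(C)C(Br)=CC[C@@](C)(O[Si](CC)(CC)CC)[C@@H]12)[C@@]1(O[Si](CC)(CC)CC)CC=C(Br)C(C)(C)C1 | intermediate
27 | (R)-[(1S,2R,3aS,7R,7aS)-4-bromo-2-hydroxy-3a,7-dimethyl-7-(triethylsilyloxy)-2,3,3a,6,7,7a-hexahydro-1H-inden-1-yl][(R)-4-bromo-5,5-dimethyl-1-(triethylsilyloxy)cyclohex-3-en-1-yl]methyl acetate | CC(=O)O[C@H]([C@@H]1[C@H](O)C[C@]2(C)C(Br)=CC[C@@](C)(O[Si](CC)(CC)CC)[C@@H]12)[C@@]1(O[Si](CC)(CC)CC)CC=C(Br)C(C)(C)C1 | intermediate
28 | (R)-[(1S,2R,3aS,4S,7R,7aS)-4-bromo-2-hydroxy-3a,7-dimethyl-7-(triethylsilyloxy)octahydro-1H-inden-1-yl][(1R,4S)-4-bromo-3,3-dimethyl-1-(triethylsilyloxy)cyclohexyl]methyl acetate | CC(=O)O[C@H]([C@@H]1[C@H](O)C[C@]2(C)[C@@H](Br)CC[C@@](C)(O[Si](CC)(CC)CC)[C@@H]12)[C@@]1(O[Si](CC)(CC)CC)CC[C@H](Br)C(C)(C)C1 | intermediate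
29 | (R)-[(1S,2R,3aS,4S,7R,7aS)-4-bromo-2,7-dihydroxy-3a,7-dimethyloctahydro-1H-inden-1-yl][(1R,4S)-4-bromo-1-hydroxy-3,3-dimethylcyclohexyl]methyl acetate | CC(=O)O[C@H]([C@@H]1[C@H](O)C[C@]2(C)[C@@H](Br)CC[C@@](C)(O)[C@@H]12)[C@@]1(O)CC[C@H](Br)C(C)(C)C1 | target

**Step count and risks**

Total step count: 18. Longest linear sequence: 12 (steps 7–18). The ring A branch (steps 1–6) joins at step 14.

Steps most likely to fail:

**Step 8.** The second bond must form at a fully substituted diene terminus, so the reaction may stop at the open-chain Michael adduct after silyl transfer. Leakage between endo and exo approach, or between the acrylate faces, would also lower the optical purity of C3a.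
- The fallback replaces catalyst control by a covalently bound auxiliary and a stoichiometric, cationic aluminium chelate.
- It sets out from 14, which is combined with (S)-3-acryloyl-4-benzyloxazolidin-2-one and Me2AlCl in CH2Cl2 at −78 °C. This gives the endo cycloadduct imide F4, whose stereoisomers are diastereomers and can be removed by chromatography or crystallisation.
- LiOOH in THF/H2O at 0 °C gives the carboxylic acid F5, and Me3SiCHN2 in MeOH/toluene leads back to the route at 15.

**Step 2.** Bond formation at the isopropylidene terminus may be slow. The acid catalyst could then protodesilylate the diene, or a [2+2] or open-chain Michael pathway and a less ordered transition state could erode yield and enantioselectivity.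
- The fallback again uses auxiliary control. It sets out from 2, which reacts with (R)-3-acryloyl-4-benzyloxazolidin-2-one and Me2AlCl in CH2Cl2 at −78 °C to give the silyl enol ether imide F1.
- Work-up with 1 M HCl gives the keto imide F2, which is purified to a single diastereomer.
- LiOOH gives (S)-2,2-dimethyl-4-oxocyclohexane-1-carboxylic acid F3, and Me3SiCHN2 leads back to the route at 5.
- Both ring A bonds are still made in the one cycloaddition event.

**Step 14.** Hydride delivery to C7a, which lies between two quaternary carbons, may be too slow or may turn into 1,2-reduction. The open transition state of the aldol addition may also give poor simple diastereoselection at C8.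
- The fallback separates the two tasks and uses a closed transition state. It sets out from 23.
- Hydrogen atom transfer hydrogenation with Mn(dpm)3 (tris(dipivaloylmethanato)manganese), PhSiH3 and t-BuOOH in i-PrOH tolerates steric crowding. It reduces both the enone alkene and the ring B vinyl bromide from the face anti to the angular methyl, giving the saturated bromo ketone F6.
- LiN(i-Pr)2 at −78 °C removes a proton from C1 rather than from the neopentyl C3, and ClTi(OiPr)3 gives the triisopropoxytitanium enolate F7. This type of enolate is known to give syn aldols from cyclic ketones.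
- Addition of 12 gives the β-hydroxy ketone F8, Ac2O/DMAP the acetate F9, and the CBS reduction of step 16 the alcohol F10.
- The Co(acac)2 conditions of step 17 then reduce only the ring A vinyl bromide, and the route is rejoined at 28.

**Further compounds**

F1 | step 2 | (R)-4-benzyl-3-[(S)-4-(tert-butyldimethylsilyloxy)-2,2-dimethylcyclohex-3-ene-1-carbonyl]oxazolidin-2-one | CC(C)(C)[Si](C)(C)OC1=CC(C)(C)[C@@H](C(=O)N2[C@H](Cc3ccccc3)COC2=O)CC1
F2 | step 2 | (R)-4-benzyl-3-[(S)-2,2-dimethyl-4-oxocyclohexane-1-carbonyl]oxazolidin-2-one | O=C1CC[C@H](C(=O)N2[C@H](Cc3ccccc3)COC2=O)C(C)(C)C1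
F3 | step 2 | (S)-2,2-dimethyl-4-oxocyclohexane-1-carboxylic acid | O=C1CC[C@H](C(=O)O)C(C)(C)C1
F4 | step 8 | (S)-4-benzyl-3-[(3aR,4R)-7-(tert-butyldimethylsilyloxy)-3a-methyl-2,3,3a,4,5,6-hexahydro-1H-indene-4-carbonyl]oxazolidin-2-one | O=C([C@@H]1CCC(O[Si](C)(C)C(C)(C)C)=C2CCC[C@]12C)N1[C@@H](Cc2ccccc2)COC1=O
F5 | step 8 | (3aR,4R)-7-(tert-butyldimethylsilyloxy)-3a-methyl-2,3,3a,4,5,6-hexahydro-1H-indene-4-carboxylic acid | OC(=O)[C@@H]1CCC(O[Si](C)(C)C(C)(C)C)=C2CCC[C@]12C
F6 | step 14 | (3aS,4S,7R,7aS)-4-bromo-3a,7-dimethyl-7-(triethylsilyloxy)octahydro-2H-inden-2-one | C1C(=O)C[C@]2(C)[C@@H](Br)CC[C@@](C)(O[Si](CC)(CC)CC)[C@@H]12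
F7 | step 14 | triisopropoxytitanium C1=C2 enolate of F6 | Br[C@H]1CC[C@@](C)(O[Si](CC)(CC)CC)[C@H]2C=C(O[Ti](OC(C)C)(OC(C)C)OC(C)C)C[C@]12C
F8 | step 14 | β-hydroxy ketone (1R,8R) with saturated 4S-bromo ring B | O[C@H]([C@@H]1C(=O)C[C@]2(C)[C@@H](Br)CC[C@@](C)(O[Si](CC)(CC)CC)[C@@H]12)[C@@]1(O[Si](CC)(CC)CC)CC=C(Br)C(C)(C)C1
F9 | step 14 | C8 acetate of F8 | CC(=O)O[C@H]([C@@H]1C(=O)C[C@]2(C)[C@@H](Br)CC[C@@](C)(O[Si](CC)(CC)CC)[C@@H]12)[C@@]1(O[Si](CC)(CC)CC)CC=C(Br)C(C)(C)C1
F10 | step 14 | (2R)-alcohol from F9 | CC(=O)O[C@H]([C@@H]1[C@H](O)C[C@]2(C)[C@@H](Br)CC[C@@](C)(O[Si](CC)(CC)CC)[C@@H]12)[C@@]1(O[Si](CC)(CC)CC)CC=C(Br)C(C)(C)C1
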